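The side chain (numbered from the ketone carbon C1') is cut at C5'–C6' and at the C4'–CH3 bond. The feature exploited is the isolated methyl stereocentre C4', flanked by the methylenes C3' and C5', with C5' bonded to the sp2 carbon C6' of the C6'=C7'–C8'=C9' diene; the dihydropyranone ring plays no part and is attached afterwards. In one flask a chiral zirconocene adds CH3 and aluminium across the terminal alkene of a silyl-protected pent-4-en-1-ol, setting (R)-C4', and the C5' metal is then cross-coupled with a dienyl iodide. The precursors are this alkenyl silyl ether and a tert-butyl iododienoate already carrying C6'–C12', both E alkenes and (S)-C10'.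

Key step: step 5

Assumption: with (−)-(NMI)2ZrCl2 the silyl ether 2 is taken to follow the sense of induction known for simple 1-alkenes, which corresponds to (R) at C4'; should a first run show the opposite sense, the (+)-antipode is used with nothing else changed.

Step 1
Reactants: 1 pent-4-en-1-ol
Product: 2 tert-butyl(dimethyl)(pent-4-en-1-yloxy)silane
Conditions: TBSCl, imidazole, CH2Cl2, 0 °C → rt
Reagents that add atoms: tert-butyldimethylsilyl chloride, CC(C)(C)[Si](C)(C)Cl
Why: Silyl ether formation at an unhindered primary alcohol under imidazole catalysis is dependable, and the TBS ether is inert to Me3Al and to the zinc reagent of step 5.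

Step 2
Reactants: 3 (S)-2-methylbutan-1-ol; 4 tert-butyl (triphenylphosphoranylidene)acetate
Product: 7 tert-butyl (2Z,4S)-2-bromo-4-methylhex-2-enoate, via (S)-2-methylbutanal 5 (not isolated), via bromo ylide 6 (not isolated)
Conditions: flask A: 3, TEMPO (1 mol%), KBr (10 mol%), NaOCl, NaHCO3, CH2Cl2/H2O, 0 °C, organic layer dried (MgSO4) and kept cold; flask B: 4 (1.3 equiv), NBS (1.3 equiv), CH2Cl2, −20 °C; solution of 5 added to B, −20 °C → rt
Reagents that add atoms: N-bromosuccinimide, O=C1CCC(=O)N1Br
Why: TEMPO/NaOCl oxidation delivers the configurationally labile aldehyde 5 cold and free of acid or base, and its Wittig reaction with the non-basic stabilised bromo ylide 6 (made by brominating 4) should place the ester trans to the sec-butyl group, i.e. the (Z)-bromoalkene, without disturbing the (S) centre brought in with 3.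

Step 3
Reactants: 7 tert-butyl (2Z,4S)-2-bromo-4-methylhex-2-enoate; 8 (E)-1,2-bis(tributylstannyl)ethene
Product: 9 tert-butyl (2E,4S)-4-methyl-2-[(E)-2-(tributylstannyl)ethenyl]hex-2-enoate
Conditions: 8 (2.5 equiv), Pd2(dba)3 (2.5 mol%), AsPh3 (20 mol%), NMP, 50 °C, dark
Reagents that add atoms: none
Why: Stille coupling of the electron-poor alkenyl bromide with one tin terminus of the distannane should proceed with retention at both partners, and the excess of 8 suppresses coupling at the second tin.

Step 4
Reactants: 9 tert-butyl (2E,4S)-4-methyl-2-[(E)-2-(tributylstannyl)ethenyl]hex-2-enoate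
Product: 10 tert-butyl (2E,4S)-2-[(E)-2-iodoethenyl]-4-methylhex-2-enoate
Conditions: I2 (1.05 equiv), CH2Cl2, 0 °C, dark; aq. Na2S2O3 wash
Reagents that add atoms: iodine, [I][I]
Why: Iododestannylation is an ipso substitution at the sp2 C–Sn bond that proceeds with retention, so the E geometry at C6'=C7' is kept and the electron-poor trisubstituted alkene is left alone.

Step 5
Reactants: 2 tert-butyl(dimethyl)(pent-4-en-1-yloxy)silane; 11 trimethylaluminium; 10 tert-butyl (2E,4S)-2-[(E)-2-iodoethenyl]-4-methylhex-2-enoate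
Product: 14 tert-butyl (2E,4S)-2-[(1E,4R)-7-[(tert-butyldimethylsilyl)oxy]-4-methylhept-1-en-1-yl]-4-methylhex-2-enoate, via alkyldimethylalane 12 (not isolated), via alkylzinc triflate 13 (not isolated)
Conditions: 2 (1.5 equiv), Me3Al (3 equiv), (−)-(NMI)2ZrCl2 [dichlorobis(1-neomenthylindenyl)zirconium] (5 mol%), (MeAlO)n (methylaluminoxane, 0.2 equiv), CH2Cl2, 0 °C → rt; volatiles removed in vacuo; Zn(OTf)2 (1.5 equiv), DMF, 70 °C; then 10 (1.0 equiv), PdCl2(DPEphos) (DPEphos = bis[2-(diphenylphosphino)phenyl] ether, 5 mol%) pre-reduced with iBu2AlH (10 mol%), DMF, rt → 50 °C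
Reagents that add atoms: none
Why: Me3Al and methylaluminoxane turn the zirconium dichloride into a cationic methylzirconocene that inserts the monosubstituted alkene of 2 (CH3 to C4', Zr to C5') and passes the primary alkyl on to aluminium (12), after which Zn(OTf)2 in DMF relays the alkyl to zinc (13) and zerovalent palladium, formed from the divalent palladium precatalyst, joins it to 10 by oxidative addition, transmetalation and reductive elimination. The closest known chemistry is the zirconium-catalysed asymmetric carboalumination of terminal alkenes run in one pot with a Negishi alkyl–alkenyl coupling. No ring is closed. The one new stereocentre, (R)-C4', is set by the chiral neomenthylindenyl ligands, which select the alkene face, so this is pure catalyst control on an achiral substrate. The step needs the metal at the terminal C5', alkyl rather than methyl transfer to palladium, and an unchanged (E)-C6'=C7' bond: the first follows from the unhindered monosubstituted alkene with only a remote silyl ether, the second from the Zn(OTf)2/DMF relay, and the third from the stereoretentive steps at the alkenyl iodide. The tert-butyl ester of 10 meets only a mild organozinc once excess Me3Al has been evaporated, and 2 is used in excess so that the more valuable iodide is the limiting partner.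

Step 6
Reactants: 14 tert-butyl (2E,4S)-2-[(1E,4R)-7-[(tert-butyldimethylsilyl)oxy]-4-methylhept-1-en-1-yl]-4-methylhex-2-enoate
Product: 15 tert-butyl (2E,4S)-2-[(1E,4R)-7-hydroxy-4-methylhept-1-en-1-yl]-4-methylhex-2-enoate
Conditions: camphorsulfonic acid (10 mol%), MeOH/CH2Cl2 (1:1), 0 °C → rt
Reagents that add atoms: none
Why: Acid-catalysed methanolysis (silyl ether cleavage) removes a primary TBS group quickly, while the tert-butyl ester and the diene are untouched by such mild acid.

Step 7
Reactants: 15 tert-butyl (2E,4S)-2-[(1E,4R)-7-hydroxy-4-methylhept-1-en-1-yl]-4-methylhex-2-enoate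
Product: 16 (4R,6E,8E,10S)-8-(tert-butoxycarbonyl)-4,10-dimethyldodeca-6,8-dienoic acid
Conditions: TEMPO (20 mol%), PhI(OAc)2 (2.5 equiv), MeCN/H2O (1:1), rt
Reagents that add atoms: water, O
Why: The TEMPO/PhI(OAc)2 oxidation takes a primary alcohol through the aldehyde hydrate to the carboxylic acid under near-neutral conditions that spare the electron-poor diene, the tert-butyl ester and both stereocentres.

Step 8
Reactants: 17 methyl (R)-3-hydroxybutanoate; 18 tert-butyl acetate
Product: 20 tert-butyl (R)-5-hydroxy-3-oxohexanoate, via lithium enolate 19 (not isolated)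
Conditions: 18 (3.5 equiv), LiN(iPr)2 (3.5 equiv), THF, −78 °C; then 17, −78 → −30 °C; AcOH quench
Reagents that add atoms: none
Why: Crossed Claisen condensation of the methyl ester with excess lithium tert-butyl acetate enolate (the first equivalent only deprotonates the hydroxyl) gives the δ-hydroxy-β-keto ester as its stable enolate, and the carbinol C–O bond is never broken, so (R) is retained.

Step 9
Reactants: 20 tert-butyl (R)-5-hydroxy-3-oxohexanoate
Product: 21 (R)-4-hydroxy-6-methyl-5,6-dihydro-2H-pyran-2-one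
Conditions: TFA/CH2Cl2 (1:4), 0 °C → rt; evaporation, trituration
Reagents that add atoms: none
Why: TFA cleaves the tert-butyl ester and the δ-hydroxyl captures the acyl carbon (acid-mediated lactonisation) to give the six-membered enol lactone with the carbinol configuration unchanged.

Step 10
Reactants: 16 (4R,6E,8E,10S)-8-(tert-butoxycarbonyl)-4,10-dimethyldodeca-6,8-dienoic acid; 21 (R)-4-hydroxy-6-methyl-5,6-dihydro-2H-pyran-2-one
Product: 23 tert-butyl (2E,4S)-2-[(1E,4R)-7-[(6R)-4-hydroxy-6-methyl-2-oxo-5,6-dihydro-2H-pyran-3-yl]-4-methyl-7-oxohept-1-en-1-yl]-4-methylhex-2-enoate, via enol ester 22 (not isolated)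
Conditions: dicyclohexylcarbodiimide (1.2 equiv), DMAP (1.2 equiv), CH2Cl2, 0 °C → rt; dilute aq. HCl wash
Reagents that add atoms: none
Why: Steglich-type activation acylates the enol oxygen of 21 to give 22, and DMAP then takes the acyl group back as an acylpyridinium/enolate pair that recombines at ring carbon C3 (Fries-type O-to-C acyl shift), driven by the chelated, strongly acidic tricarbonyl and free of any strong base that could epimerise C10' through the dienolate.

Step 11
Reactants: 23 tert-butyl ester of the target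
Product: 24 (2E,4S)-2-[(1E,4R)-7-[(6R)-4-hydroxy-6-methyl-2-oxo-5,6-dihydro-2H-pyran-3-yl]-4-methyl-7-oxohept-1-en-1-yl]-4-methylhex-2-enoic acid
Conditions: TFA/CH2Cl2 (1:4), 0 °C → rt
Reagents that add atoms: none
Why: Acidolysis of the tert-butyl ester (loss of 2-methylpropene) frees the dienoic acid, while the acyl dihydropyranone, both alkene geometries and all three stereocentres should be stable to cold TFA.

Compound list
1 | pent-4-en-1-ol | C=CCCCO | starting material
2 | tert-butyl(dimethyl)(pent-4-en-1-yloxy)silane | C=CCCCO[Si](C)(C)C(C)(C)C | intermediate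
3 | (S)-2-methylbutan-1-ol | CC[C@H](C)CO | starting material
4 | tert-butyl (triphenylphosphoranylidene)acetate | CC(C)(C)OC(=O)C=P(c1ccccc1)(c1ccccc1)c1ccccc1 | starting material
5 | (S)-2-methylbutanal | CC[C@H](C)C=O | intermediate
6 | tert-butyl bromo(triphenylphosphoranylidene)acetate (bromo ylide) | CC(C)(C)OC(=O)C(Br)=P(c1ccccc1)(c1ccccc1)c1ccccc1 | intermediate
7 | tert-butyl (2Z,4S)-2-bromo-4-methylhex-2-enoate | CC[C@H](C)/C=C(\Br)C(=O)OC(C)(C)C | intermediate
8 | (E)-1,2-bis(tributylstannyl)ethene | CCCC[Sn](CCCC)(CCCC)/C=C/[Sn](CCCC)(CCCC)CCCC | starting material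
9 | tert-butyl (2E,4S)-4-methyl-2-[(E)-2-(tributylstannyl)ethenyl]hex-2-enoate | CC[C@H](C)/C=C(\C=C\[Sn](CCCC)(CCCC)CCCC)C(=O)OC(C)(C)C | intermediate
10 | tert-butyl (2E,4S)-2-[(E)-2-iodoethenyl]-4-methylhex-2-enoate | CC[C@H](C)/C=C(\C=C\I)C(=O)OC(C)(C)C | intermediate
11 | trimethylaluminium | C[Al](C)C | starting material
12 | (R)-{5-[(tert-butyldimethylsilyl)oxy]-2-methylpentyl}dimethylalane | C[C@H](CCCO[Si](C)(C)C(C)(C)C)C[Al](C)C | intermediate
13 | {(2R)-5-[(tert-butyldimethylsilyl)oxy]-2-methylpentyl}zinc triflate | C[C@H](CCCO[Si](C)(C)C(C)(C)C)C[Zn]OS(=O)(=O)C(F)(F)F | intermediate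
14 | tert-butyl (2E,4S)-2-[(1E,4R)-7-[(tert-butyldimethylsilyl)oxy]-4-methylhept-1-en-1-yl]-4-methylhex-2-enoate | CC[C@H](C)/C=C(\C=C\C[C@H](C)CCCO[Si](C)(C)C(C)(C)C)C(=O)OC(C)(C)C | intermediate
15 | tert-butyl (2E,4S)-2-[(1E,4R)-7-hydroxy-4-methylhept-1-en-1-yl]-4-methylhex-2-enoate | CC[C@H](C)/C=C(\C=C\C[C@H](C)CCCO)C(=O)OC(C)(C)C | intermediate
16 | (4R,6E,8E,10S)-8-(tert-butoxycarbonyl)-4,10-dimethyldodeca-6,8-dienoic acid | CC[C@H](C)/C=C(\C=C\C[C@H](C)CCC(=O)O)C(=O)OC(C)(C)C | intermediate
17 | methyl (R)-3-hydroxybutanoate | C[C@@H](O)CC(=O)OC | starting material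
18 | tert-butyl acetate | CC(=O)OC(C)(C)C | starting material
19 | lithium enolate of tert-butyl acetate | [Li]OC(=C)OC(C)(C)C | intermediate
20 | tert-butyl (R)-5-hydroxy-3-oxohexanoate | C[C@@H](O)CC(=O)CC(=O)OC(C)(C)C | intermediate
21 | (R)-4-hydroxy-6-methyl-5,6-dihydro-2H-pyran-2-one | C[C@@H]1CC(O)=CC(=O)O1 | intermediate
22 | (6R)-6-methyl-2-oxo-5,6-dihydro-2H-pyran-4-yl (4R,6E,8E,10S)-8-(tert-butoxycarbonyl)-4,10-dimethyldodeca-6,8-dienoate (enol ester) | CC[C@H](C)/C=C(\C=C\C[C@H](C)CCC(=O)OC1=CC(=O)O[C@H](C)C1)C(=O)OC(C)(C)C | intermediate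
23 | tert-butyl (2E,4S)-2-[(1E,4R)-7-[(6R)-4-hydroxy-6-methyl-2-oxo-5,6-dihydro-2H-pyran-3-yl]-4-methyl-7-oxohept-1-en-1-yl]-4-methylhex-2-enoate | CC[C@H](C)/C=C(\C=C\C[C@H](C)CCC(=O)C1=C(O)C[C@@H](C)OC1=O)C(=O)OC(C)(C)C | intermediate
24 | (2E,4S)-2-[(1E,4R)-7-[(6R)-4-hydroxy-6-methyl-2-oxo-5,6-dihydro-2H-pyran-3-yl]-4-methyl-7-oxohept-1-en-1-yl]-4-methylhex-2-enoic acid | CC[C@H](C)/C=C(\C=C\C[C@H](C)CCC(=O)C1=C(O)C[C@@H](C)OC1=O)C(=O)O | target

Total step count: 11 steps.
Longest linear sequence: 8 steps (3 → 24 through steps 2, 3, 4, 5, 6, 7, 10 and 11).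

Steps most likely to fail

Step 5. Face selection in the methylalumination may be incomplete, which would leave a C4' epimer that cannot be removed later. Methyl instead of alkyl may also be transferred to palladium, or the alkylmetal may be protonated before it couples. The fallback sets out from 2 (and uses 10) and returns at 14. The carboalumination is run as in step 5, but alane 12 is oxidised with O2 to (R)-5-[(tert-butyldimethylsilyl)oxy]-2-methylpentan-1-ol F1. Lipase-mediated acetylation (Amano PS lipase, vinyl acetate) is expected to acetylate the minor enantiomer faster, giving (S)-5-[(tert-butyldimethylsilyl)oxy]-2-methylpentyl acetate F2, which is removed by chromatography. Appel iodination (I2, PPh3, imidazole) of the upgraded alcohol gives tert-butyl{[(4R)-5-iodo-4-methylpentyl]oxy}dimethylsilane F3. Zinc insertion (Zn dust, LiCl, THF) gives {(2R)-5-[(tert-butyldimethylsilyl)oxy]-2-methylpentyl}zinc iodide F4, and a separate Negishi coupling with 10 (Pd(PPh3)4, THF) should return 14.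

Step 3. Coupling may go on at the second tin terminus, the stannane may be protonated off, or oxidative addition to the hindered bromide may be slow. The fallback sets out from 7 and returns at 10, so that 9 and step 4 are bypassed. Sonogashira coupling with ethynyltrimethylsilane (PdCl2(PPh3)2, CuI, iPr2NH) should give tert-butyl (2E,4S)-4-methyl-2-[(trimethylsilyl)ethynyl]hex-2-enoate F5. Desilylation (K2CO3, MeOH, 0 °C) gives tert-butyl (2E,4S)-2-ethynyl-4-methylhex-2-enoate F6. Syn hydrozirconation of the terminal alkyne (Cp2Zr(H)Cl, THF, 0 °C) gives the (E)-alkenylzirconocene chloride F7, and iodinolysis with I2 should give 10 with the E geometry fixed by the syn addition.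

Step 10. The acyl group may stall on oxygen without shifting to C3, or the activated acid may rearrange to an N-acylurea. The fallback sets out from 16 (and uses 17) and returns at 23. Acid 16 is condensed with Meldrum's acid (dicyclohexylcarbodiimide, DMAP, CH2Cl2) to the acyl Meldrum's acid F8. Heating F8 with 17 in toluene at 80 °C gives, through the acylketene, the β-keto ester of methyl (R)-3-hydroxybutanoate F9. Dieckmann closure of the active methylene onto the methyl ester (KOtBu, 1.05 equiv, THF, 0 °C) should then give 23.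

Further compounds
F1 | step 5 | (R)-5-[(tert-butyldimethylsilyl)oxy]-2-methylpentan-1-ol | C[C@H](CCCO[Si](C)(C)C(C)(C)C)CO
F2 | step 5 | (S)-5-[(tert-butyldimethylsilyl)oxy]-2-methylpentyl acetate | C[C@@H](CCCO[Si](C)(C)C(C)(C)C)COC(C)=O
F3 | step 5 | tert-butyl{[(4R)-5-iodo-4-methylpentyl]oxy}dimethylsilane | C[C@H](CCCO[Si](C)(C)C(C)(C)C)CI
F4 | step 5 | {(2R)-5-[(tert-butyldimethylsilyl)oxy]-2-methylpentyl}zinc iodide | C[C@H](CCCO[Si](C)(C)C(C)(C)C)C[Zn]I
F5 | step 3 | tert-butyl (2E,4S)-4-methyl-2-[(trimethylsilyl)ethynyl]hex-2-enoate | CC[C@H](C)/C=C(\C#C[Si](C)(C)C)C(=O)OC(C)(C)C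
F6 | step 3 | tert-butyl (2E,4S)-2-ethynyl-4-methylhex-2-enoate | CC[C@H](C)/C=C(\C#C)C(=O)OC(C)(C)C
F7 | step 3 | chlorobis(cyclopentadienyl){(1E,3E,5S)-3-(tert-butoxycarbonyl)-5-methylhepta-1,3-dien-1-yl}zirconium | CC[C@H](C)/C=C(\C=C\[Zr](Cl)(C1C=CC=C1)C1C=CC=C1)C(=O)OC(C)(C)C
F8 | step 10 | tert-butyl (2E,4S)-2-[(1E,4R)-7-(2,2-dimethyl-4,6-dioxo-1,3-dioxan-5-ylidene)-7-hydroxy-4-methylhept-1-en-1-yl]-4-methylhex-2-enoate | CC[C@H](C)/C=C(\C=C\C[C@H](C)CCC(O)=C1C(=O)OC(C)(C)OC1=O)C(=O)OC(C)(C)C
F9 | step 10 | methyl (3R)-3-{[(6R,8E,10E,12S)-10-(tert-butoxycarbonyl)-6,12-dimethyl-3-oxotetradeca-8,10-dienoyl]oxy}butanoate | CC[C@H](C)/C=C(\C=C\C[C@H](C)CCC(=O)CC(=O)O[C@H](C)CC(=O)OC)C(=O)OC(C)(C)C
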